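(All runs were generated by integration with constants of no real substance.)

A rate constant stays the same from flask to flask at one temperature, so flasks at 40 °C can differ in a step that takes partner through partner concentration times time, which I call the exposure.

| flask | substrate | partner | temperature | remark | time |
|---|---|---|---|---|---|
| ash | 0.19 M | 0.11 M | 25 °C | run made earlier |  |
| birch | 0.19 M | 0.30 M | 40 °C | run made earlier |  |
| cedar | 0.14 M | 0.209 M | 25 °C | run made earlier |  |
| red | 0.10 M | 0.100 M | 40 °C |  | 60 h |
| teal | 0.19 M | 0.209 M | 40 °C |  | 20 h |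

| run | time / h | target / % | substrate / % |
|---|---|---|---|
| ash | 6.00 | 2 | 55 |
| ash | 12.0 | 0 | 34 |
| ash | 15.0 | 0 | 28 |
| ash | 25.0 | 7 | 12 |
| ash | 30.0 | 6 | 8 |
| birch | 3.00 | 2 | 18 |
| birch | 6.00 | 9 | 10 |
| birch | 8.00 | 8 | 6 |
| birch | 12.0 | 18 | 3 |
| birch | 15.0 | 24 | 4 |
| cedar | 2.00 | 0 | 85 |
| cedar | 4.00 | 0 | 70 |
| cedar | 8.00 | 1 | 51 |
| cedar | 15.0 | 1 | 28 |
| cedar | 30.0 | 9 | 11 |

(each reading ± 2 percentage points)

- the analysis behind the earlier runs scatters by 2 percentage points, standard deviation

- which of the two ends with the higher amount of target, in percent of the substrate charged ("neither" if they lie within 2 percentage points) (red / teal / neither)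
- target at the end, in percent of the substrate charged, red
- target at the end, in percent of the substrate charged, teal

The birch run stood at the temperature of red and teal. Its substrate falls to 18 % by 3.00 h, a half-life near 1.21 h, far shorter than teal's 20 h. Yet target reaches just 24 % at 15.0 h, so substrate seems to pass into an intermediate that gives target slowly.

Suppose that step takes partner, and that partner stays near its charge, which makes the step pseudo-first-order. Then the natural logarithm of the charge over what has not become target grows in step with exposure. That logarithm per unit of exposure is the yield constant. Birch has an exposure of 270 M·min, which gives 1.69 × 10⁻⁵ M⁻¹ s⁻¹, a reading that carries the scatter.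

Red has 360 M·min and teal 251 M·min, so red gets more exposure. My reckoning gives red 30.6 % and teal 22.5 %. The forecast says red ends higher, with 32 % (24 % to 45 %) for red and 22 % (17 % to 28 %) for teal, adding of red “A weaker partner order would push this higher”.

Red ends at 25.2 % and teal at 19.0 %, so red is higher.

    substrate → intermediate (k = 1.20 × 10⁻⁴ s⁻¹, Ea = 92.0 kJ mol⁻¹)
    substrate ⇌ dormant form (K = 0.560, k = 2.70 × 10⁻⁵ s⁻¹, Ea = 93.0 kJ mol⁻¹, ΔH = −43.0 kJ mol⁻¹)
    partner + intermediate → target (k = 2.20 × 10⁻⁵ M⁻¹ s⁻¹, Ea = 71.0 kJ mol⁻¹)
    2 intermediate → homo product (k = 1.90 × 10⁻⁵ M⁻¹ s⁻¹, Ea = 66.0 kJ mol⁻¹)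
    (constants at 40 °C)

Red's logarithm comes to 0.793 of the reckoned value. A neighbour flask, red with 0.040 M of partner, has an exposure of 144 M·min and holds 10.9 % target, which is 0.787 of its reckoned value. Red has not come to rest: at 60.0 h it still holds 42.8 % intermediate. Left until 600 h, red stands at 51.7 % target, 46.3 % homo product and 1.94 % intermediate.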